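**Retrosynthetic overview**
1. Target ⇐ 34 by one hydrogenation of C14=C15 and C18=CH2 (sets C14, C15, C18) ⇐ ring C closed last (C6–C12 bond, ring-D enamide plus allylic bromide) ⇐ C22 from carbonylation of a C14 enol triflate.
2. Key disconnection: rings B and A are made together from a 2-acylcyclobutanone carrying an alkyne on quaternary C8. Conia-ene closure C15–C9 gives ring B, then the four-membered ketone ring (C10, C15, C16, C17) takes up C9 and C11 (C10 moves from C15 to C11) and becomes cyclohexenone ring A.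
3. Enabling feature: C15, the CH shared by rings A and B, lies between the ring-A carbonyl C10 and the ester-bearing ring-B carbon C14. With C14 at the ketone level, C15 is the central carbon of a 1,3-diketone (nucleophilic, with a labile bond to C10 in a strained ring), and the tetrasubstituted enone C9=C11 is an alkyne. The C14 ketone is later converted into the ester.
4. Ring E ⇐ Nozaki–Hiyama–Kishi closure (C2–C18). Ring D ⇐ amide–aldehyde condensation after one-carbon homologation of an imide-derived hydroxylactam. C5/C8 ⇐ chiral-base desymmetrisation of a meso cyclohexene-fused imide and two convex-face C-alkylations; cleavage of the cyclohexene gives the C13–C14 and C4–C3 arms.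
5. Ring order: five-membered lactam (from the imide) → ring D → ring E → rings B + A (key step) → ring C.

Key step: step 18

Remark on numbering (text only): C1 lactam C=O; C2 CHOH; C3, C4 ring-E CH2; C5, C8 quaternary carbons; C6 CH; C7 NCH2 of ring D; C9=C11 enone C=C; C10 ketone; C12 allylic CH2; C13 ring-B CH2; C14 CH(CO2Me); C15 ring A/B CH; C16, C17 ring-A CH2; C18 CHMe; C19 NCH2 of ring E; C21 CH2OAc; C22 ester carbon. Rings: A cyclohexenone, B cyclopentane, C cyclohexene, D lactam, E nine-membered ring.

Step 2 uses the enantiomer of the lithium amide that removes the ring-fusion hydrogen that leads to 4 as drawn.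

**Route**

Step 1
Reactants: 1 cis-1,2,3,6-tetrahydrophthalimide; 2 2,3-dibromopropene
Product: 3 N-(2-bromoallyl)-cis-1,2,3,6-tetrahydrophthalimide (meso)
Conditions: K2CO3, DMF, rt
Reagents that add atoms: none
Why: N-alkylation of the imide anion (SN2 at the allylic CH2Br, the vinylic bromide is inert) installs C19, C18 and the future C18 methyl carbon together with the handle for ring E.

Step 2
Reactants: 3 N-(2-bromoallyl) imide
Product: 4 imide with a CH2OSi(i-Pr)3 group on ring-fusion carbon C5 (cis-fused)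
Conditions: C2-symmetric bis(1-phenylethyl)amine (enantiomer giving 4), n-BuLi, LiCl, THF, −100 °C; then i-Pr3SiOCH2Cl, −78 °C
Reagents that add atoms: (triisopropylsiloxy)methyl chloride, ClCO[Si](C(C)C)(C(C)C)C(C)C
Why: Enantiotopic-proton-selective deprotonation of the meso imide by a chiral lithium amide, then enolate C-alkylation on the convex face (cis ring fusion kept), sets quaternary C5, the stereocentre from which C8 and C6 are relayed.

Step 3
Reactants: 4 C5-alkylated imide
Product: 6 ethoxylactam (C6–OEt), via hydroxylactam 5 (not isolated)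
Conditions: NaBH4, EtOH, −20 °C; then HCl/EtOH (pH 2), 0 °C
Reagents that add atoms: ethanol, CCO
Why: Regioselective hydride reduction of the unsymmetrical imide at the carbonyl next to the quaternary carbon (known behaviour of NaBH4 with 2,2-disubstituted succinimides), then N-acyl N,O-acetal formation; the acetal centre is a mixture and is destroyed later.

Step 4
Reactants: 6 ethoxylactam
Product: 8 C8-ethynyl ethoxylactam with free C21–OH, via silylalkyne 7 (not isolated)
Conditions: LiN(i-Pr)2, THF, −78 °C; TMS-EBX, −78 → −20 °C; then Bu4NF, 0 °C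
Reagents that add atoms: 1-[(trimethylsilyl)ethynyl]-1,2-benziodoxol-3(1H)-one, C[Si](C)(C)C#CI1OC(=O)c2ccccc12
Why: Electrophilic α-alkynylation of the lactam enolate with an ethynylbenziodoxolone; the electrophile enters on the convex face of the cis-fused bicycle, cis to the CH2O group, which sets quaternary C8 next to C5, and fluoride then removes both silyl groups.

Step 5
Reactants: 8 C8-ethynyl ethoxylactam
Product: 9 propargylic alcohol (C12–OH) diol
Conditions: LiN(i-Pr)2 (3.2 equiv), THF, −78 °C; (CH2O)n, → rt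
Reagents that add atoms: formaldehyde (from paraformaldehyde), C=O
Why: Acetylide hydroxymethylation adds C12; the C21 alkoxide is a spectator because its hemiformal reverts on work-up.

Step 6
Reactants: 9 diol
Product: 11 aldehyde–lactol, via ozonide 10 (not isolated)
Conditions: O3, CH2Cl2, −78 °C (indicator endpoint); then Me2S
Reagents that add atoms: ozone, [O-][O+]=O
Why: Ozonolysis of the cis-disubstituted cyclohexene (more electron-rich than the alkyne and the bromoalkene); the C3 aldehyde is captured by the neighbouring C21–OH as a five-membered lactol, which differentiates the two arms and leaves C14 as the free aldehyde.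

Step 7
Reactants: 11 aldehyde–lactol
Product: 12 C14 carboxylic acid
Conditions: NaClO2, NaH2PO4, 2-methyl-2-butene, t-BuOH/H2O, 0 °C
Reagents that add atoms: sodium chlorite, [Na+].[O-]Cl=O
Why: Pinnick oxidation takes the free aldehyde; the lactol is expected to survive buffered chlorite.

Step 8
Reactants: 12 acid
Product: 13 N-methoxy-N-methylamide at C14
Conditions: MeNH(OMe)·HCl, EDC·HCl, HOBt, N-methylmorpholine, CH2Cl2, 0 °C → rt
Reagents that add atoms: N,O-dimethylhydroxylamine hydrochloride, CNOC.Cl
Why: Carbodiimide amide coupling; the N-methoxy-N-methylamide masks C14 through steps 9–16 (inert to ylide, chromium and borane) and is the acyl donor of step 17.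

Step 9
Reactants: 13 ethoxylactam amide
Product: 14 hydroxylactam (C6–OH)
Conditions: 1 M HCl, THF, rt
Reagents that add atoms: water, O
Why: Acid hydrolysis of the N-acyl N,O-acetal gives the hydroxylactam, the ring tautomer of the C6 aldehyde.

Step 10
Reactants: 14 hydroxylactam–lactol
Product: 15 ring-opened amide with two methyl enol ethers (C2 and C7 added)
Conditions: MeOCH2PPh3Cl, KN(SiMe3)2 (6 equiv), THF, 0 °C → rt
Reagents that add atoms: (methoxymethyl)triphenylphosphonium chloride, COC[P+](c1ccccc1)(c1ccccc1)c1ccccc1.[Cl-]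
Why: Double Wittig methoxymethylenation; lactol and hydroxylactam react through their open aldehyde forms, homologating C3 to C2 and C6 to C7 in one operation while the N-methoxy-N-methylamide is untouched.

Step 11
Reactants: 15 diol
Product: 16 bis(tert-butyldimethylsilyl) ether (C12–O, C21–O)
Conditions: TBSCl, imidazole, DMF, 0 °C
Reagents that add atoms: tert-butyldimethylsilyl chloride, CC(C)(C)[Si](C)(C)Cl
Why: Silylation of the two primary alcohols stops the C21–OH from forming a lactol with the C2 aldehyde freed in step 12.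

Step 12
Reactants: 16 bis(enol ether)
Product: 17 ring-D hydroxylactam (C7–OH) with free C2 aldehyde
Conditions: 0.5 M HCl, THF, 0 °C
Reagents that add atoms: water, O
Why: Enol ether hydrolysis; the C7 aldehyde is trapped by the secondary amide as the six-membered N-acyl hemiaminal (ring D), while the C2 aldehyde stays free because a seven-membered aminal is not competitive.

Step 13
Reactants: 17 aldehyde with N-(2-bromoallyl) group
Product: 18 ring-E allylic alcohol (both C2 epimers, exocyclic methylene at C18)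
Conditions: CrCl2 (6 equiv), NiCl2 (2 mol %), DMSO/THF, rt, 0.005 M
Reagents that add atoms: none
Why: Nozaki–Hiyama–Kishi coupling: the alkenylchromium species from the 2-bromoallyl group adds to the aldehyde (not to the amide) and closes the nine-membered ring E; the carbinol configuration is not relied on and is reset in steps 14 and 15.

Step 14
Reactants: 18 allylic alcohol
Product: 19 α-methylene ketone (C2=O)
Conditions: MnO2, CH2Cl2, rt
Reagents that add atoms: none
Why: MnO2 oxidises the allylic alcohol selectively; the hemiaminal OH and the silyl ethers are not affected.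

Step 15
Reactants: 19 enone
Product: 20 (2R)-allylic alcohol
Conditions: (S)-2-methyl-CBS-oxazaborolidine (0.2 equiv), catecholborane, toluene, −78 °C
Reagents that add atoms: none
Why: Corey–Bakshi–Shibata reduction; the (S)-catalyst treats the alkenyl side of the ketone as the large group and should give the (R)-alcohol by reagent control, with catecholborane sparing the alkyne and the exocyclic alkene.

Step 16
Reactants: 20 allylic alcohol
Product: 21 tetrakis-silyl ether (TBS also on C2–O and on the C7 hemiaminal O)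
Conditions: TBSCl, imidazole, DMAP, DMF, 40 °C
Reagents that add atoms: tert-butyldimethylsilyl chloride, CC(C)(C)[Si](C)(C)Cl
Why: Silylation protects the C2 alcohol and turns the base-labile hemiaminal into an N,O-silyl acetal before the enolate chemistry of step 17.

Step 17
Reactants: 21 N-methoxy-N-methylamide; 22 cyclobutanone
Product: 23 2-acylcyclobutanone (C14 ketone between C13 and C15)
Conditions: 22, LiN(i-Pr)2, THF, −78 °C; then 21, −78 → 0 °C
Reagents that add atoms: none
Why: C-acylation of the cyclobutanone lithium enolate by the N-methoxy-N-methylamide (the chelated tetrahedral intermediate prevents over-addition) gives the 1,3-diketone; its stereocentre at C15 is irrelevant because it is enolised.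

Step 18
Reactants: 23 2-acylcyclobutanone with tethered alkyne
Product: 25 tetracyclic vinylogous β-diketone with rings A and B, via spirodione 24 (not isolated)
Conditions: (Ph3P)AuNTf2 (5 mol %), toluene, 60 °C; then NaOMe, MeOH/THF, 0 °C → rt; AcOH
Reagents that add atoms: none
Why: Proposed new method: monovalent gold activates the alkyne and the enol of the 2-acylcyclobutanone adds through its central carbon C15 to C9 (Conia-ene), closing ring B as a spiro 2-acyl-2-alkenylcyclobutanone 24. Methoxide then adds to the strained, non-enolisable four-ring ketone, retro-Claisen cleavage of C10–C15 releases an ester dienolate, and vinylogous Dieckmann attack of its γ-carbon C11 on the ester closes ring A, a net 1,3-acyl shift that enlarges the cyclobutanone by the two former alkyne carbons. Closest known reaction types are the gold-catalysed Conia-ene cyclisation of 1,3-dicarbonyl compounds onto alkynes and the 1,3-acyl shift of 2-vinylcyclobutanones to cyclohexenones; their one-flask union on a 2-acylcyclobutanone is new. Ring B closes 5-exo-dig and ring A closes by 6-exo-trig acyl substitution at C10. No permanent stereocentre is created, since C15 stays enolisable and is set in step 26. The step needs C- over O-cyclisation in the gold stage (the 5-exo geometry with the C14 ketone inside the new ring), attack of methoxide on the four-ring ketone and not on C14 (ring strain), and γ- over α-reclosure (α-attack only returns 24, whereas γ-attack gives the six-ring vinylogous β-diketonate, the thermodynamic sink).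

Step 19
Reactants: 25 vinylogous β-diketone
Product: 26 dienyl triflate (C14–OTf, C14=C15)
Conditions: PhNTf2, Et3N, DMAP (cat.), CH2Cl2, 0 °C → rt
Reagents that add atoms: N-phenylbis(trifluoromethanesulfonimide), O=S(=O)(N(c1ccccc1)S(=O)(=O)C(F)(F)F)C(F)(F)F
Why: O-sulfonylation of the vinylogous diketone enolate; the ring-B oxygen is expected to react because the ring-A oxygen is flanked by C11 with its silyloxymethyl group.

Step 20
Reactants: 26 dienyl triflate
Product: 27 dienoate (C14–CO2Me)
Conditions: Pd(OAc)2, dppf, CO (1 atm), MeOH, Et3N, DMF, 60 °C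
Reagents that add atoms: carbon monoxide, [C-]#[O+]; methanol, CO
Why: Palladium-catalysed methoxycarbonylation of the alkenyl triflate introduces C22 and leaves C14=C15 for the final stereodefining hydrogenation.

Step 21
Reactants: 27 tetrakis-silyl ether
Product: 28 diol (C12–OH, C21–OH) with C7–OMe lactam and C2–OTBS
Conditions: PPTS, MeOH, rt
Reagents that add atoms: methanol, CO
Why: Acid methanolysis removes the two primary silyl ethers and exchanges the hemiaminal silyl ether for methoxy, while the hindered secondary C2 silyl ether should remain.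

Step 22
Reactants: 28 diol
Product: 29 allylic bromide (C12–Br)
Conditions: CBr4, PPh3, 2,6-lutidine, CH2Cl2, −20 °C
Reagents that add atoms: carbon tetrabromide, BrC(Br)(Br)Br
Why: Appel bromination takes the allylic primary alcohol; the neopentyl C21–OH is spared because SN2 at a neopentyl carbon is very slow.

Step 23
Reactants: 29 allylic bromide with C7–OMe lactam
Product: 32 pentacyclic lactam with ring C closed, via enamide 30 (not isolated), via iminium triflate 31 (not isolated)
Conditions: TMSOTf (2.2 equiv), 2,6-di-tert-butyl-4-methylpyridine, CH2Cl2, −40 → 0 °C; AgOTf, rt; Et3SiH, −20 °C; aq. NaHCO3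
Reagents that add atoms: none
Why: Proposed new method: TMSOTf ionises the N-acyl N,O-acetal and the hindered base turns the N-acyliminium ion into the ring-D enamide, silver triflate abstracts bromide and the enamide β-carbon C6 captures the allylic cation at C12 in a 6-exo closure of ring C (only the face of ring D that carries C9 can reach, so C6 is set by C8), and Et3SiH reduces the new bicyclic N-acyliminium ion to the C7 methylene; closest known reaction types are acid-mediated C-alkylation of enamides by allylic or benzylic cations and silane reduction of N-acyliminium ions.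

Step 24
Reactants: 32 primary alcohol
Product: 33 C21 acetate
Conditions: Ac2O, Et3N, DMAP (cat.), CH2Cl2, 0 °C
Reagents that add atoms: acetic anhydride, CC(=O)OC(C)=O
Why: Acylation of the only free hydroxyl; C2–O is still silylated, so no selectivity is needed.

Step 25
Reactants: 33 silyl ether
Product: 34 C2 alcohol
Conditions: HF·pyridine, THF, 0 °C → rt
Reagents that add atoms: none
Why: Fluoride desilylation frees the C2 hydroxyl that directs step 26; the acetate is stable to HF·pyridine.

Step 26
Reactants: 34 dienoate with C18 exocyclic methylene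
Product: 35 target CNP0123592.1
Conditions: H2 (50 bar), [Ir(cod)(PCy3)(py)]PF6 (cat.), CH2Cl2, rt
Reagents that add atoms: none
Why: Directed homogeneous hydrogenation: the C2–OH delivers hydrogen to C18 on its own ring face (methyl trans to OH, as with 2-methylenecycloalkanols), and the lactam carbonyl on the same face of ring B delivers H2 cis across C14=C15 from the face that gives the only unstrained A/B fusion at C15, so C14 follows by syn addition while the tetrasubstituted enone is left.

**Compound list**
1 | cis-1,2,3,6-tetrahydrophthalimide (meso) | O=C1[C@@H]2CC=CC[C@@H]2C(=O)N1 | starting material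
2 | 2,3-dibromopropene | C=C(Br)CBr | starting material
3 | N-(2-bromoprop-2-en-1-yl)-cis-1,2,3,6-tetrahydrophthalimide (meso) | C=C(Br)CN1C(=O)[C@H]2CC=CC[C@H]2C1=O | intermediate
4 | imide 3 with CH2OSi(i-Pr)3 on ring-fusion carbon C5, cis to the remaining ring-fusion H | C=C(Br)CN1C(=O)[C@H]2CC=CC[C@@]2(CO[Si](C(C)C)(C(C)C)C(C)C)C1=O | intermediate
5 | hydroxylactam of 4 (C6–OH, carbonyl next to C5 reduced) | C=C(Br)CN1C(=O)[C@H]2CC=CC[C@@]2(CO[Si](C(C)C)(C(C)C)C(C)C)C1O | intermediate
6 | ethoxylactam of 4 (C6–OEt, epimers at C6) | C=C(Br)CN1C(=O)[C@H]2CC=CC[C@@]2(CO[Si](C(C)C)(C(C)C)C(C)C)C1OCC | intermediate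
7 | 6 with (trimethylsilyl)ethynyl on C8, cis to the CH2O group on C5 | C=C(Br)CN1C(=O)[C@@]2(C#C[Si](C)(C)C)CC=CC[C@@]2(CO[Si](C(C)C)(C(C)C)C(C)C)C1OCC | intermediate
8 | C8-ethynyl ethoxylactam with free C21–OH | C=C(Br)CN1C(=O)[C@@]2(C#C)CC=CC[C@@]2(CO)C1OCC | intermediate
9 | C8-(3-hydroxyprop-1-ynyl) ethoxylactam diol | C=C(Br)CN1C(=O)[C@@]2(C#CCO)CC=CC[C@@]2(CO)C1OCC | intermediate
10 | ozonide (1,2,4-trioxolane) of the cyclohexene of 9 | C=C(Br)CN1C(=O)[C@@]2(C#CCO)CC3OOC(O3)C[C@@]2(CO)C1OCC | intermediate
11 | monocyclic lactam: C8 bears CH2CHO (C13–C14) and the hydroxypropynyl group; C5 is spiro to a 2-hydroxytetrahydrofuran (C3 lactol with C21–O) | C=C(Br)CN1C(=O)[C@@](C#CCO)(CC=O)[C@]2(COC(O)C2)C1OCC | intermediate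
12 | C14 carboxylic acid of 11 | C=C(Br)CN1C(=O)[C@@](C#CCO)(CC(=O)O)[C@]2(COC(O)C2)C1OCC | intermediate
13 | N-methoxy-N-methylamide of 12 | C=C(Br)CN1C(=O)[C@@](C#CCO)(CC(=O)N(C)OC)[C@]2(COC(O)C2)C1OCC | intermediate
14 | hydroxylactam (C6–OH) of 13 | C=C(Br)CN1C(=O)[C@@](C#CCO)(CC(=O)N(C)OC)[C@]2(COC(O)C2)C1O | intermediate
15 | N-(2-bromoallyl) secondary amide; C5 bears CH2OH, CH2CH=CHOMe (C4–C2) and CH=CHOMe (C6–C7) | C=C(Br)CNC(=O)[C@@](C#CCO)(CC(=O)N(C)OC)[C@@](CO)(CC=COC)C=COC | intermediate
16 | bis-TBS ether of 15 (C12–O, C21–O) | C=C(Br)CNC(=O)[C@@](C#CCO[Si](C)(C)C(C)(C)C)(CC(=O)N(C)OC)[C@@](CO[Si](C)(C)C(C)(C)C)(CC=COC)C=COC | intermediate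
17 | six-membered hydroxylactam (ring D, C7–OH) with CH2CH2CHO (C4–C2) on C5 | C=C(Br)CN1C(=O)[C@@](C#CCO[Si](C)(C)C(C)(C)C)(CC(=O)N(C)OC)[C@@](CO[Si](C)(C)C(C)(C)C)(CCC=O)CC1O | intermediate
18 | rings D and E: C2 carbinol (both epimers), exocyclic methylene on C18 | C=C1CN2C(=O)[C@@](C#CCO[Si](C)(C)C(C)(C)C)(CC(=O)N(C)OC)[C@@](CO[Si](C)(C)C(C)(C)C)(CCC1O)CC2O | intermediate
19 | α-methylene ketone (C2=O) | C=C1CN2C(=O)[C@@](C#CCO[Si](C)(C)C(C)(C)C)(CC(=O)N(C)OC)[C@@](CO[Si](C)(C)C(C)(C)C)(CCC1=O)CC2O | intermediate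
20 | (2R)-allylic alcohol | C=C1CN2C(=O)[C@@](C#CCO[Si](C)(C)C(C)(C)C)(CC(=O)N(C)OC)[C@@](CO[Si](C)(C)C(C)(C)C)(CC[C@H]1O)CC2O | intermediate
21 | 20 with TBS also on C2–O and on the C7 hemiaminal O | C=C1CN2C(=O)[C@@](C#CCO[Si](C)(C)C(C)(C)C)(CC(=O)N(C)OC)[C@@](CO[Si](C)(C)C(C)(C)C)(CC[C@H]1O[Si](C)(C)C(C)(C)C)CC2O[Si](C)(C)C(C)(C)C | intermediate
22 | cyclobutanone | O=C1CCC1 | starting material
23 | 2-acylcyclobutanone: C14 ketone between C13 and cyclobutanone α-carbon C15 (C15 mobile) | C=C1CN2C(=O)[C@@](C#CCO[Si](C)(C)C(C)(C)C)(CC(=O)C3CCC3=O)[C@@](CO[Si](C)(C)C(C)(C)C)(CC[C@H]1O[Si](C)(C)C(C)(C)C)CC2O[Si](C)(C)C(C)(C)C | intermediate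
24 | spirodione: ring B closed (C15–C9), C15 spiro to the cyclobutanone, exocyclic C9=C11 | C=C1CN2C(=O)[C@@]3(CC(=O)C4(CCC4=O)C3=CCO[Si](C)(C)C(C)(C)C)[C@@](CO[Si](C)(C)C(C)(C)C)(CC[C@H]1O[Si](C)(C)C(C)(C)C)CC2O[Si](C)(C)C(C)(C)C | intermediate
25 | tetracycle (rings A, B, D, E): ring-A enone C10(=O)–C11=C9, ring-B ketone C14, enolisable C15–H (drawn as the diketo tautomer) | C=C1CN2C(=O)[C@@]3(CC(=O)C4CCC(=O)C(CO[Si](C)(C)C(C)(C)C)=C34)[C@@](CO[Si](C)(C)C(C)(C)C)(CC[C@H]1O[Si](C)(C)C(C)(C)C)CC2O[Si](C)(C)C(C)(C)C | intermediate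
26 | dienyl triflate (C14–OTf, C14=C15) | C=C1CN2C(=O)[C@@]3(CC(OS(=O)(=O)C(F)(F)F)=C4CCC(=O)C(CO[Si](C)(C)C(C)(C)C)=C34)[C@@](CO[Si](C)(C)C(C)(C)C)(CC[C@H]1O[Si](C)(C)C(C)(C)C)CC2O[Si](C)(C)C(C)(C)C | intermediate
27 | dienoate (C14–CO2Me, C14=C15) | C=C1CN2C(=O)[C@@]3(CC(C(=O)OC)=C4CCC(=O)C(CO[Si](C)(C)C(C)(C)C)=C34)[C@@](CO[Si](C)(C)C(C)(C)C)(CC[C@H]1O[Si](C)(C)C(C)(C)C)CC2O[Si](C)(C)C(C)(C)C | intermediate
28 | diol (C12–OH, C21–OH), C7–OMe lactam, C2–OTBS | C=C1CN2C(=O)[C@@]3(CC(C(=O)OC)=C4CCC(=O)C(CO)=C34)[C@@](CO)(CC[C@H]1O[Si](C)(C)C(C)(C)C)CC2OC | intermediate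
29 | allylic bromide (C12–Br) | C=C1CN2C(=O)[C@@]3(CC(C(=O)OC)=C4CCC(=O)C(CBr)=C34)[C@@](CO)(CC[C@H]1O[Si](C)(C)C(C)(C)C)CC2OC | intermediate
30 | ring-D enamide (C6=C7) bromide, C21–OTMS | C=C1CN2C(=O)[C@@]3(CC(C(=O)OC)=C4CCC(=O)C(CBr)=C34)[C@@](CO[Si](C)(C)C)(CC[C@H]1O[Si](C)(C)C(C)(C)C)C=C2 | intermediate
31 | N-acyliminium triflate with ring C closed (C6–C12) | COC(=O)C=1C[C@@]23C(=O)[N+]4=C[C@@H](CC5=C2C=1CCC5=O)[C@]3(CO[Si](C)(C)C)CC[C@@H](O[Si](C)(C)C(C)(C)C)C(=C)C4.[O-]S(=O)(=O)C(F)(F)F | intermediate
32 | pentacyclic lactam (rings A–E): C21–OH, C2–OTBS, C14=C15, C18=CH2 | COC(=O)C=1C[C@@]23C(=O)N4C[C@@H](CC5=C2C=1CCC5=O)[C@]3(CO)CC[C@@H](O[Si](C)(C)C(C)(C)C)C(=C)C4 | intermediate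
33 | C21 acetate of 32 | COC(=O)C=1C[C@@]23C(=O)N4C[C@@H](CC5=C2C=1CCC5=O)[C@]3(COC(C)=O)CC[C@@H](O[Si](C)(C)C(C)(C)C)C(=C)C4 | intermediate
34 | C2 alcohol: 14,15-didehydro-18-methylene precursor of the target | COC(=O)C=1C[C@@]23C(=O)N4C[C@@H](CC5=C2C=1CCC5=O)[C@]3(COC(C)=O)CC[C@@H](O)C(=C)C4 | intermediate
35 | CNP0123592.1 | COC(=O)[C@@H]1C[C@@]23C(=O)N4C[C@@H](CC5=C2[C@@H]1CCC5=O)[C@]3(COC(C)=O)CC[C@@H](O)[C@H](C)C4 | target

**Step count and risks**

Total steps: 26. Longest linear sequence: 26 steps (from 1; 2 and 22 are bought).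

Step 18 (labelled). The gold-bound enol may cyclise through oxygen, or the internal alkyne may not be engaged; in the base stage, O-acylation or return to the four-membered ring may compete with γ-closure. The fallback sets out from 21 and comes back at 25, using known cut-and-sew C–C activation. 21 is reduced with i-Bu2AlH to the C14 aldehyde F1. The lithium enolate of 22 adds to it and the aldolate is silylated with Et3SiCl, giving the β-triethylsilyloxy 2-alkylcyclobutanone F2. Monovalent rhodium ([Rh(C2H4)2Cl]2, P(3,5-(CF3)2C6H3)3, dioxane, 130 °C) inserts into the cyclobutanone C–C bond next to the substituted carbon; alkyne insertion and reductive elimination form rings A and B of the enone F3. PPTS/MeOH at −10 °C frees the C14 alcohol F4, and Dess–Martin oxidation gives 25.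

Step 23 (labelled). The first N-acyliminium ion may be lost before the enamide forms, or the allylic cation may be captured by a carbonyl oxygen instead of C6. The fallback sets out from 29 and comes back at 32. TMSOTf/i-Pr2NEt and mild aqueous work-up give the isolated ring-D enamide bromide F5. Bu3SnH/AIBN (benzene, 80 °C, slow addition) then generates the allylic radical, which adds 6-exo to the enamide β-carbon; the α-amido radical is reduced to the C7 methylene.

Step 4. C-alkynylation of a hindered lactam enolate next to a quaternary carbon may lose to proton transfer or to decomposition of the iodine reagent. The fallback sets out from 6 and comes back at 8. The enolate of 6 is hydroxymethylated with monomeric formaldehyde to the C8 hydroxymethyl lactam F6, on the same convex face. Dess–Martin oxidation gives the quaternary aldehyde F7, Ohira–Bestmann alkynylation gives the ethynyl silyl ether F8, and Bu4NF gives 8.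

**Further compounds**
F1 | step 18 | C14 aldehyde from 21 | C=C1CN2C(=O)[C@@](C#CCO[Si](C)(C)C(C)(C)C)(CC=O)[C@@](CO[Si](C)(C)C(C)(C)C)(CC[C@H]1O[Si](C)(C)C(C)(C)C)CC2O[Si](C)(C)C(C)(C)C
F2 | step 18 | β-triethylsilyloxy 2-alkylcyclobutanone (aldol adduct, mixture at C14 and C15) | C=C1CN2C(=O)[C@@](C#CCO[Si](C)(C)C(C)(C)C)(CC(O[Si](CC)(CC)CC)C3CCC3=O)[C@@](CO[Si](C)(C)C(C)(C)C)(CC[C@H]1O[Si](C)(C)C(C)(C)C)CC2O[Si](C)(C)C(C)(C)C
F3 | step 18 | cut-and-sew enone with rings A and B, C14–OSiEt3 | C=C1CN2C(=O)[C@@]3(CC(O[Si](CC)(CC)CC)C4CCC(=O)C(CO[Si](C)(C)C(C)(C)C)=C34)[C@@](CO[Si](C)(C)C(C)(C)C)(CC[C@H]1O[Si](C)(C)C(C)(C)C)CC2O[Si](C)(C)C(C)(C)C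
F4 | step 18 | C14 alcohol of F3 | C=C1CN2C(=O)[C@@]3(CC(O)C4CCC(=O)C(CO[Si](C)(C)C(C)(C)C)=C34)[C@@](CO[Si](C)(C)C(C)(C)C)(CC[C@H]1O[Si](C)(C)C(C)(C)C)CC2O[Si](C)(C)C(C)(C)C
F5 | step 23 | ring-D enamide bromide with free C21–OH | C=C1CN2C(=O)[C@@]3(CC(C(=O)OC)=C4CCC(=O)C(CBr)=C34)[C@@](CO)(CC[C@H]1O[Si](C)(C)C(C)(C)C)C=C2
F6 | step 4 | C8 hydroxymethyl ethoxylactam | C=C(Br)CN1C(=O)[C@@]2(CO)CC=CC[C@@]2(CO[Si](C(C)C)(C(C)C)C(C)C)C1OCC
F7 | step 4 | C8 aldehyde | C=C(Br)CN1C(=O)[C@@]2(C=O)CC=CC[C@@]2(CO[Si](C(C)C)(C(C)C)C(C)C)C1OCC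
F8 | step 4 | C8 ethynyl ethoxylactam with C21–OSi(i-Pr)3 | C=C(Br)CN1C(=O)[C@@]2(C#C)CC=CC[C@@]2(CO[Si](C(C)C)(C(C)C)C(C)C)C1OCC
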